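**Retrosynthetic overview**
- Planaic acid is a depside with no stereocentre: ring A (2,4-dimethoxy-6-pentylbenzoyl) acylates O4 of ring B (2-methoxy-6-pentylbenzoic acid). The route rests on ring A: C2–C5, with oxygen on C2 and C4, correspond to a 1,3-dioxygenated buta-1,3-diene, and C1, C6, the ester carbonyl and the C6 pentyl chain correspond to an oct-2-ynoate.
- Last disconnections: the ring B acid is released from a tert-butyl ester, and the C2 methyl ether of ring A comes from O-methylation of a salicylate-type phenol.
- Key disconnection: bonds C1–C2 and C5–C6 of ring A, leading back to the oct-2-ynoate ester of the ring B phenol and 1,3-dimethoxy-1-(trimethylsilyloxy)buta-1,3-diene. The hindered depside ester is therefore made earlier, as an unhindered alkynoate ester.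
- Ring B is bought intact as methyl olivetolate and adjusted by 4-O-benzylation, 2-O-methylation, exchange of the methyl for a tert-butyl ester and debenzylation.
- Ring order: ring B is present from the start; ring A is built last, in step 8.

Key step: step 8

Assumption: the double-bond geometry of the silyl ketene acetal diene is without consequence, because that carbon becomes aromatic C2 of ring A; the E isomer is drawn.

**Route**

Step 1
Reactants: 1 methyl 2,4-dihydroxy-6-pentylbenzoate (methyl olivetolate)
Product: 2 methyl 4-(benzyloxy)-2-hydroxy-6-pentylbenzoate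
Conditions: BnBr (1.05 equiv), K2CO3 (1.1 equiv), acetone, reflux
Reagents that add atoms: benzyl bromide, BrCc1ccccc1
Why: Williamson etherification should occur at the 4-OH only, since it is the more acidic and unhindered phenol, whereas the 2-OH is held in a hydrogen bond to the ester carbonyl.

Step 2
Reactants: 2 methyl 4-(benzyloxy)-2-hydroxy-6-pentylbenzoate
Product: 3 methyl 4-(benzyloxy)-2-methoxy-6-pentylbenzoate
Conditions: MeI (3 equiv), K2CO3 (2 equiv), DMF, 50 °C
Reagents that add atoms: iodomethane, CI
Why: Williamson O-methylation of the remaining chelated phenol should go to completion in a dipolar aprotic solvent with excess iodomethane.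

Step 3
Reactants: 3 methyl 4-(benzyloxy)-2-methoxy-6-pentylbenzoate
Product: 5 4-(benzyloxy)-2-methoxy-6-pentylbenzoic acid, via potassium 4-(benzyloxy)-2-methoxy-6-pentylbenzoate 4 (not isolated)
Conditions: KOH (10 equiv), DMSO/H2O 4:1, 100 °C; then 1 M HCl, 0 °C, to pH 3
Reagents that add atoms: potassium hydroxide, [K+].[OH-]
Why: Saponification of the 2,6-disubstituted benzoate should proceed with poorly solvated hydroxide in aqueous DMSO, and cold, mild acidification should avoid decarboxylation of the electron-rich acid.

Step 4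
Reactants: 5 4-(benzyloxy)-2-methoxy-6-pentylbenzoic acid
Product: 6 tert-butyl 4-(benzyloxy)-2-methoxy-6-pentylbenzoate
Conditions: Me2NCH(OtBu)2 (4 equiv), PhMe, 80 °C
Reagents that add atoms: N,N-dimethylformamide di-tert-butyl acetal, CN(C)C(OC(C)(C)C)OC(C)(C)C
Why: Esterification with an amide acetal alkylates the carboxylate at oxygen, so the steric shielding of the carbonyl carbon should not matter and no strong acid is present.

Step 5
Reactants: 6 tert-butyl 4-(benzyloxy)-2-methoxy-6-pentylbenzoate
Product: 7 tert-butyl 4-hydroxy-2-methoxy-6-pentylbenzoate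
Conditions: H2 (1 atm), 10% Pd/C, EtOAc, rt
Reagents that add atoms: none
Why: Catalytic hydrogenolysis should cleave the benzyl aryl ether and leave the tert-butyl ester and the methyl ether untouched.

Step 6
Reactants: 7 tert-butyl 4-hydroxy-2-methoxy-6-pentylbenzoate; 8 oct-2-ynoic acid
Product: 10 tert-butyl 2-methoxy-4-(oct-2-ynoyloxy)-6-pentylbenzoate, via N,N'-dicyclohexyl-O-(oct-2-ynoyl)isourea 9 (not isolated)
Conditions: DCC (1.2 equiv), DMAP (0.05 equiv), CH2Cl2, 0 °C to rt
Reagents that add atoms: none
Why: Steglich esterification of an unhindered phenol with a linear alkynoic acid should be fast, and keeping DMAP catalytic and the mixture cold should limit conjugate addition to the ynoate.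

Step 7
Reactants: 11 methyl (E)-3-methoxybut-2-enoate
Product: 13 (E)-1,3-dimethoxy-1-(trimethylsilyloxy)buta-1,3-diene, via lithium 1,3-dimethoxybuta-1,3-dien-1-olate 12 (not isolated)
Conditions: LiN(iPr)2 (1.1 equiv), THF, −78 °C; then Me3SiCl (1.2 equiv), −78 °C to rt; filtered under argon, concentrated, used at once
Reagents that add atoms: chlorotrimethylsilane, C[Si](C)(C)Cl
Why: Kinetic deprotonation of the vinylogous ester at its γ-methyl group gives the extended dienolate, and O-silylation by the hard silyl chloride should give the silyl ketene acetal diene.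

Step 8
Reactants: 10 tert-butyl 2-methoxy-4-(oct-2-ynoyloxy)-6-pentylbenzoate; 13 (E)-1,3-dimethoxy-1-(trimethylsilyloxy)buta-1,3-diene
Product: 16 tert-butyl 4-[(2-hydroxy-4-methoxy-6-pentylbenzoyl)oxy]-2-methoxy-6-pentylbenzoate, via cyclohexa-1,4-diene cycloadduct 14 (not isolated), via aryl trimethylsilyl ether 15 (not isolated)
Conditions: 13 (3 equiv), PhMe, 120 °C, sealed tube; then 0.5 M HCl, THF, 0 °C
Reagents that add atoms: none
Why: This is a normal-electron-demand Diels–Alder reaction in which the HOMO of diene 13 has its largest coefficient on the terminal CH2 and the LUMO of aryl ynoate 10 has its largest coefficient on the pentyl-bearing β-carbon, so a concerted but asynchronous [4+2] cycloaddition should form C5–C6 of ring A slightly ahead of C1–C2, and this pairing secures the required regiochemistry. Ring A is closed as a six-membered carbocycle by intermolecular [4+2] annulation, both new σ-bonds arising in the one cycloaddition event; the cyclohexa-1,4-diene 14 should then aromatise by 1,4-elimination of methanol to the aryl silyl ether 15, which dilute acid hydrolyses to the hydrogen-bonded phenol 16. The closest known reaction type is the cycloaddition of 1-alkoxy-1-silyloxybuta-1,3-dienes with acetylenic esters to give salicylates. No stereocentre persists, since the ketal carbon of 14 is formed racemic and becomes aromatic C2. The aryl ester lowers the alkyne LUMO more than an alkyl ester would, the tert-butyl ester is shielded by its two ortho substituents and stays a spectator, and the excess diene is destroyed in the acidic work-up.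

Step 9
Reactants: 16 tert-butyl 4-[(2-hydroxy-4-methoxy-6-pentylbenzoyl)oxy]-2-methoxy-6-pentylbenzoate
Product: 17 tert-butyl 4-[(2,4-dimethoxy-6-pentylbenzoyl)oxy]-2-methoxy-6-pentylbenzoate
Conditions: MeI (5 equiv), K2CO3 (3 equiv), DMF, rt to 40 °C
Reagents that add atoms: iodomethane, CI
Why: Williamson O-methylation of the chelated phenol should proceed under anhydrous carbonate conditions, and the depside ester should survive because its carbonyl is flanked by two ortho substituents.

Step 10
Reactants: 17 tert-butyl 4-[(2,4-dimethoxy-6-pentylbenzoyl)oxy]-2-methoxy-6-pentylbenzoate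
Product: 18 planaic acid, 4-[(2,4-dimethoxy-6-pentylbenzoyl)oxy]-2-methoxy-6-pentylbenzoic acid
Conditions: CF3CO2H/CH2Cl2 1:4, 0 °C to rt
Reagents that add atoms: none
Why: Acidolysis of the tert-butyl ester goes by alkyl–oxygen fission with loss of 2-methylpropene, so it should be insensitive to the hindrance at the carbonyl and should leave the aryl ester and the methyl ethers intact.

**Compound list**
1 | methyl 2,4-dihydroxy-6-pentylbenzoate (methyl olivetolate) | CCCCCc1cc(O)cc(O)c1C(=O)OC | starting material
2 | methyl 4-(benzyloxy)-2-hydroxy-6-pentylbenzoate | CCCCCc1cc(OCc2ccccc2)cc(O)c1C(=O)OC | intermediate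
3 | methyl 4-(benzyloxy)-2-methoxy-6-pentylbenzoate | CCCCCc1cc(OCc2ccccc2)cc(OC)c1C(=O)OC | intermediate
4 | potassium 4-(benzyloxy)-2-methoxy-6-pentylbenzoate | CCCCCc1cc(OCc2ccccc2)cc(OC)c1C(=O)[O-].[K+] | intermediate
5 | 4-(benzyloxy)-2-methoxy-6-pentylbenzoic acid | CCCCCc1cc(OCc2ccccc2)cc(OC)c1C(=O)O | intermediate
6 | tert-butyl 4-(benzyloxy)-2-methoxy-6-pentylbenzoate | CCCCCc1cc(OCc2ccccc2)cc(OC)c1C(=O)OC(C)(C)C | intermediate
7 | tert-butyl 4-hydroxy-2-methoxy-6-pentylbenzoate | CCCCCc1cc(O)cc(OC)c1C(=O)OC(C)(C)C | intermediate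
8 | oct-2-ynoic acid | CCCCCC#CC(=O)O | starting material
9 | N,N'-dicyclohexyl-O-(oct-2-ynoyl)isourea | CCCCCC#CC(=O)OC(=NC1CCCCC1)NC1CCCCC1 | intermediate
10 | tert-butyl 2-methoxy-4-(oct-2-ynoyloxy)-6-pentylbenzoate | CCCCCC#CC(=O)Oc1cc(CCCCC)c(C(=O)OC(C)(C)C)c(OC)c1 | intermediate
11 | methyl (E)-3-methoxybut-2-enoate | CO/C(C)=C/C(=O)OC | starting material
12 | lithium 1,3-dimethoxybuta-1,3-dien-1-olate (double-bond geometry as in 13) | C=C(OC)/C=C(\OC)[O-].[Li+] | intermediate
13 | (E)-1,3-dimethoxy-1-(trimethylsilyloxy)buta-1,3-diene | C=C(OC)/C=C(\OC)O[Si](C)(C)C | intermediate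
14 | tert-butyl 4-{[4,6-dimethoxy-2-pentyl-6-(trimethylsilyloxy)cyclohexa-1,4-diene-1-carbonyl]oxy}-2-methoxy-6-pentylbenzoate (racemic at the ketal carbon) | CCCCCC1=C(C(=O)Oc2cc(CCCCC)c(C(=O)OC(C)(C)C)c(OC)c2)C(OC)(O[Si](C)(C)C)C=C(OC)C1 | intermediate
15 | tert-butyl 2-methoxy-4-{[4-methoxy-2-pentyl-6-(trimethylsilyloxy)benzoyl]oxy}-6-pentylbenzoate | CCCCCc1cc(OC)cc(O[Si](C)(C)C)c1C(=O)Oc1cc(CCCCC)c(C(=O)OC(C)(C)C)c(OC)c1 | intermediate
16 | tert-butyl 4-[(2-hydroxy-4-methoxy-6-pentylbenzoyl)oxy]-2-methoxy-6-pentylbenzoate | CCCCCc1cc(OC)cc(O)c1C(=O)Oc1cc(CCCCC)c(C(=O)OC(C)(C)C)c(OC)c1 | intermediate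
17 | tert-butyl 4-[(2,4-dimethoxy-6-pentylbenzoyl)oxy]-2-methoxy-6-pentylbenzoate | CCCCCc1cc(OC)cc(OC)c1C(=O)Oc1cc(CCCCC)c(C(=O)OC(C)(C)C)c(OC)c1 | intermediate
18 | planaic acid, 4-[(2,4-dimethoxy-6-pentylbenzoyl)oxy]-2-methoxy-6-pentylbenzoic acid | CCCCCc1cc(OC(=O)c2c(CCCCC)cc(OC)cc2OC)cc(OC)c1C(=O)O | target

**Step count**
Total steps: 10. Longest linear sequence: 9 steps (steps 1–6, 8, 9 and 10 from compound 1); the diene branch (step 7) joins at step 8.

**Steps most likely to fail**

Step 8. The internal 3-alkyl ynoate may be too sluggish a dienophile, so that at the temperature needed the silyl ketene acetal diene is consumed by silyl migration, hydrolysis or addition without ring closure before the cycloaddition is complete. The fallback gives up the benzannulation and makes the depside bond by a classical acylation; it sets out from 1 and 7 and comes back at 17, so that steps 6 to 9 are not needed.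
- Exhaustive methylation of 1 (MeI, K2CO3, DMF, 60 °C) should give methyl 2,4-dimethoxy-6-pentylbenzoate F1.
- KOH in aqueous DMSO at 100 °C should give potassium 2,4-dimethoxy-6-pentylbenzoate F2, which cold dilute HCl converts into 2,4-dimethoxy-6-pentylbenzoic acid F3.
- (COCl)2 with catalytic DMF in CH2Cl2 should give 2,4-dimethoxy-6-pentylbenzoyl chloride F4.
- Phenol 7 is deprotonated with NaH in THF at 0 °C to sodium 4-(tert-butoxycarbonyl)-3-methoxy-5-pentylphenolate F5, and acylation of this phenoxide by F4 should give 17. The electron-rich acid chloride has acylium character and the nucleophile is an unhindered phenoxide, which is what makes this hindered ester formation workable.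

Step 3. Hydroxide may attack the doubly ortho-substituted ester carbonyl too slowly, and forcing the hydrolysis or acidifying carelessly may cause decarboxylation of the electron-rich acid. The fallback replaces hydrolysis by a reduction–oxidation detour; it sets out from 3 and comes back at 5.
- LiAlH4 in THF at 0 °C should reduce the ester to [4-(benzyloxy)-2-methoxy-6-pentylphenyl]methanol F6, since hydride is small enough to reach the hindered carbonyl.
- MnO2 in CH2Cl2 should oxidise the benzylic alcohol to 4-(benzyloxy)-2-methoxy-6-pentylbenzaldehyde F7.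
- Pinnick oxidation (NaClO2, NaH2PO4, 2-methyl-2-butene, tBuOH/H2O) should give acid 5; the alkene scavenges hypochlorite so that the electron-rich ring is not chlorinated.

Step 10. The tert-butyl cation released in strong acid may alkylate the electron-rich aromatic rings, or prolonged exposure to acid may start decarboxylation of the liberated acid. The fallback avoids protic ionisation in strong acid; it sets out from 17 and comes back at 18.
- Me3SiOSO2CF3 with Et3N in CH2Cl2 at 0 °C should convert the tert-butyl ester, with loss of 2-methylpropene under amine buffering, into trimethylsilyl 4-[(2,4-dimethoxy-6-pentylbenzoyl)oxy]-2-methoxy-6-pentylbenzoate F8.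
- Neutral aqueous work-up should hydrolyse the silyl ester to 18.

**Further compounds**
F1 | step 8 | methyl 2,4-dimethoxy-6-pentylbenzoate | CCCCCc1cc(OC)cc(OC)c1C(=O)OC
F2 | step 8 | potassium 2,4-dimethoxy-6-pentylbenzoate | CCCCCc1cc(OC)cc(OC)c1C(=O)[O-].[K+]
F3 | step 8 | 2,4-dimethoxy-6-pentylbenzoic acid | CCCCCc1cc(OC)cc(OC)c1C(=O)O
F4 | step 8 | 2,4-dimethoxy-6-pentylbenzoyl chloride | CCCCCc1cc(OC)cc(OC)c1C(=O)Cl
F5 | step 8 | sodium 4-(tert-butoxycarbonyl)-3-methoxy-5-pentylphenolate | CCCCCc1cc([O-])cc(OC)c1C(=O)OC(C)(C)C.[Na+]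
F6 | step 3 | [4-(benzyloxy)-2-methoxy-6-pentylphenyl]methanol | CCCCCc1cc(OCc2ccccc2)cc(OC)c1CO
F7 | step 3 | 4-(benzyloxy)-2-methoxy-6-pentylbenzaldehyde | CCCCCc1cc(OCc2ccccc2)cc(OC)c1C=O
F8 | step 10 | trimethylsilyl 4-[(2,4-dimethoxy-6-pentylbenzoyl)oxy]-2-methoxy-6-pentylbenzoate | CCCCCc1cc(OC(=O)c2c(CCCCC)cc(OC)cc2OC)cc(OC)c1C(=O)O[Si](C)(C)C
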